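Rings: A is the 2,4,6-trihydroxyphenoxy ring on the central ring B, C is the 1,4-diether ring on B, and D is the far 2,4,6-trihydroxyphenoxy ring. The last retrosynthetic cut is at eight O–alkyl bonds (six OMe, two OEt).
Ring A is then cut at C1–C6, C2–C3 and C4–C5. Its ether carbon C1 and the adjacent hydroxylated C2 are the two carbons of an aryloxyketene (ring B–O–CH=C=O), and the H/O pairs C3–C4 and C5–C6 are two molecules of HC≡C–OEt.
The ketene goes back to an aryloxyacetyl chloride, so the crowded A–B ether oxygen is set by a plain O-alkylation. The B–C and C–D ethers are cut at their unhindered aryl carbons (on ring B and at C4 of ring C) for CuI couplings.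
Forward: rings D, C and B are bought as phenols. D is joined to C, then C to B (which already carries OCH2CO2Me), the ester is taken to the acid chloride, ring A is built last, and all alkyl ethers are removed.
Stereochemistry: the target has no stereocentre. Only regiochemistry needs control, and it follows from the polarity of the ynol ether.

Key step: step 8

Remark: Ar denotes the rings B–C–D unit 3-[2,6-dimethoxy-4-(2,4,6-trimethoxyphenoxy)phenoxy]-5-methoxyphenyl. Ring A is numbered from its ether carbon C1 through the ketene-derived hydroxylated carbon C2 round to C6. The five carbon-supplying starting materials are assumed to be catalogue chemicals, with ethoxyacetylene as its solution in hexanes.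

Step 1
Reactants: 1 4-bromo-2,6-dimethoxyphenol
Product: 2 2-(benzyloxy)-5-bromo-1,3-dimethoxybenzene
Conditions: BnBr, K2CO3, DMF, rt
Reagents that add atoms: benzyl bromide, BrCc1ccccc1
Why: Williamson ether synthesis, in which the phenoxide of 1 is benzylated, the aryl bromide stays inert, and masking the hydroxyl stops 1 from acting as its own nucleophile in the next coupling.

Step 2
Reactants: 2 2-(benzyloxy)-5-bromo-1,3-dimethoxybenzene; 3 2,4,6-trimethoxyphenol
Product: 4 2-(benzyloxy)-1,3-dimethoxy-5-(2,4,6-trimethoxyphenoxy)benzene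
Conditions: CuI (10 mol%), picolinic acid (20 mol%), K3PO4, DMSO, 90 °C, Ar
Reagents that add atoms: none
Why: Ullmann-type diaryl ether synthesis, for which CuI/picolinic acid is established with di-ortho-substituted phenols; all crowding sits on the nucleophile because the C–Br carbon of 2 is flanked by two hydrogens, and exclusion of air protects the oxidisable phenol 3.

Step 3
Reactants: 4 2-(benzyloxy)-1,3-dimethoxy-5-(2,4,6-trimethoxyphenoxy)benzene
Product: 5 2,6-dimethoxy-4-(2,4,6-trimethoxyphenoxy)phenol
Conditions: H2 (1 atm), 10% Pd/C, EtOAc/EtOH, rt; product kept under Ar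
Reagents that add atoms: none
Why: Catalytic hydrogenolysis cleaves only the benzylic C–O bond, the aryl methyl ethers and the diaryl ether being inert and no halogen being left to reduce.

Step 4
Reactants: 6 3-bromo-5-methoxyphenol; 7 methyl bromoacetate
Product: 8 methyl 2-(3-bromo-5-methoxyphenoxy)acetate
Conditions: K2CO3, acetone, reflux
Reagents that add atoms: none
Why: Williamson ether synthesis with a reactive α-bromo ester under weak base, which installs the two carbons that become C1 and C2 of ring A and keeps the aryl bromide for the next coupling.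

Step 5
Reactants: 5 2,6-dimethoxy-4-(2,4,6-trimethoxyphenoxy)phenol; 8 methyl 2-(3-bromo-5-methoxyphenoxy)acetate
Product: 9 methyl 2-{3-[2,6-dimethoxy-4-(2,4,6-trimethoxyphenoxy)phenoxy]-5-methoxyphenoxy}acetate
Conditions: CuI (10 mol%), picolinic acid (20 mol%), anhydrous K3PO4, 4 Å MS, DMSO, 85 °C, Ar
Reagents that add atoms: none
Why: Second Ullmann-type diaryl ether synthesis on the same logic (hindered phenoxide, unhindered aryl bromide with two inductively activating meta oxygens); the methyl ester should tolerate dry phosphate base, and any portion that is hydrolysed converges on acid 10 in the next step.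

Step 6
Reactants: 9 methyl 2-{3-[2,6-dimethoxy-4-(2,4,6-trimethoxyphenoxy)phenoxy]-5-methoxyphenoxy}acetate
Product: 10 2-{3-[2,6-dimethoxy-4-(2,4,6-trimethoxyphenoxy)phenoxy]-5-methoxyphenoxy}acetic acid
Conditions: LiOH, THF/MeOH/H2O, rt; then 1 M HCl
Reagents that add atoms: lithium hydroxide, [Li+].[OH-]
Why: Ester saponification at room temperature, to which all aryl ethers are inert, followed by mild acidification to free the acid.

Step 7
Reactants: 10 2-{3-[2,6-dimethoxy-4-(2,4,6-trimethoxyphenoxy)phenoxy]-5-methoxyphenoxy}acetic acid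
Product: 11 2-{3-[2,6-dimethoxy-4-(2,4,6-trimethoxyphenoxy)phenoxy]-5-methoxyphenoxy}acetyl chloride
Conditions: 1-chloro-N,N,2-trimethylpropenylamine, CH2Cl2, 0 °C → rt; evaporate, high vacuum, use crude
Reagents that add atoms: 1-chloro-N,N,2-trimethylpropenylamine, CC(C)=C(Cl)N(C)C
Why: Acid chloride formation with an α-chloroenamine runs under neutral conditions without HCl, oxalyl chloride or a chloroiminium salt, so the very electron-rich rings B and D should be neither acylated nor formylated and ring B should not close onto the acyl group to a benzofuranone.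

Step 8
Reactants: 11 2-{3-[2,6-dimethoxy-4-(2,4,6-trimethoxyphenoxy)phenoxy]-5-methoxyphenoxy}acetyl chloride; 12 ethoxyacetylene (two molecules are incorporated)
Product: 19 2-{3-[2,6-dimethoxy-4-(2,4,6-trimethoxyphenoxy)phenoxy]-5-methoxyphenoxy}-3,5-diethoxyphenol, via aryloxyketene 13 (not isolated), via 4-aryloxy-3-ethoxycyclobutenone 14 (not isolated), via vinylketene 15 (not isolated), via 4-vinylcyclobutenone 16 (not isolated), via dienylketene 17 (not isolated), via cyclohexadienone 18 (not isolated)
Conditions: 12 (10 equiv, hexane solution), Et3N (1.3 equiv, slow addition), toluene, 0 °C → rt; salt filtered off under Ar; sealed vessel, 80 → 105 °C; then K2CO3, MeOH, rt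
Reagents that add atoms: none
Why: Proposed new method: Et3N dehydrochlorinates 11 to aryloxyketene 13, the unsubstituted carbon of 12 attacks the ketene carbonyl carbon (future C2) and the ketene α-carbon (C1) closes onto the ethoxy-bearing carbon (C6) to give cyclobutenone 14, which on heating opens by 4-electron electrocyclic cleavage of C1–C2 to vinylketene 15. Ketene 15 takes up a second 12 in the same sense (C2–C3 and C4–C5 form) to give 16, and reversible opening of 16 at its transient C2–C5 bond gives dienylketene 17, only the isomer with the ketene and the enol ether arm cis on the central double bond being drained onward. Ring A closes by a thermal disrotatory 6-electron electrocyclisation of 17 that rejoins C1 and C2, and dienone 18 tautomerises to phenol 19, so the net new ring bonds are C1–C6, C2–C3 and C4–C5. The closest known reaction types are the [2+2] cycloaddition of ketenes made from acid chlorides with alkoxyalkynes to give 3-alkoxycyclobutenones and the Danheiser benzannulation of cyclobutenones with alkoxyalkynes; what is new is letting one alkyne serve both stages in one flask, starting from an aryloxyketene. The step needs regioselectivity in both cycloadditions, which the polarity of the ynol ether (nucleophilic terminal carbon) against the electrophilic ketene carbonyl carbon secures and which puts oxygen on C4 and C6 and hydrogen on C3 and C5, and it needs the aryloxy donor on the sp3 carbon of 14 to rotate outward so that only hydrogen points into the closing terminus of 17. No stereocentre survives (the sp3 carbons of 14, 16 and 18 are racemic and transient), and slow base addition, excess 12, removal of the ammonium salt before heating, a ceiling of 105 °C against retro-ene decay of 12 and a final methanolysis of any O-acylated phenol guard the material balance.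

Step 9
Reactants: 19 2-{3-[2,6-dimethoxy-4-(2,4,6-trimethoxyphenoxy)phenoxy]-5-methoxyphenoxy}-3,5-diethoxyphenol
Product: 20 CNP0159471.0, 2-{3-[2,6-dihydroxy-4-(2,4,6-trihydroxyphenoxy)phenoxy]-5-hydroxyphenoxy}benzene-1,3,5-triol
Conditions: BBr3 (excess), CH2Cl2, −78 °C → rt, Ar; H2O quench; EtOAc extraction, Sephadex LH-20 under Ar
Reagents that add atoms: none
Why: Lewis acid ether cleavage in which bromide attacks the sp3 carbon of each boron-complexed alkyl aryl ether, so methyl and (more slowly) ethyl groups leave as alkyl bromides while the three diaryl ether links, which offer no sp3 carbon, should persist.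

Compound list
1 | 4-bromo-2,6-dimethoxyphenol | COc1cc(Br)cc(OC)c1O | starting material
2 | 2-(benzyloxy)-5-bromo-1,3-dimethoxybenzene | COc1cc(Br)cc(OC)c1OCc2ccccc2 | intermediate
3 | 2,4,6-trimethoxyphenol | COc1cc(OC)c(O)c(OC)c1 | starting material
4 | 2-(benzyloxy)-1,3-dimethoxy-5-(2,4,6-trimethoxyphenoxy)benzene | COc1cc(OC)c(Oc2cc(OC)c(OCc3ccccc3)c(OC)c2)c(OC)c1 | intermediate
5 | 2,6-dimethoxy-4-(2,4,6-trimethoxyphenoxy)phenol | COc1cc(OC)c(Oc2cc(OC)c(O)c(OC)c2)c(OC)c1 | intermediate
6 | 3-bromo-5-methoxyphenol | COc1cc(O)cc(Br)c1 | starting material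
7 | methyl bromoacetate | COC(=O)CBr | starting material
8 | methyl 2-(3-bromo-5-methoxyphenoxy)acetate | COC(=O)COc1cc(OC)cc(Br)c1 | intermediate
9 | methyl 2-{3-[2,6-dimethoxy-4-(2,4,6-trimethoxyphenoxy)phenoxy]-5-methoxyphenoxy}acetate | COC(=O)COc1cc(OC)cc(Oc2c(OC)cc(Oc3c(OC)cc(OC)cc3OC)cc2OC)c1 | intermediate
10 | 2-{3-[2,6-dimethoxy-4-(2,4,6-trimethoxyphenoxy)phenoxy]-5-methoxyphenoxy}acetic acid | OC(=O)COc1cc(OC)cc(Oc2c(OC)cc(Oc3c(OC)cc(OC)cc3OC)cc2OC)c1 | intermediate
11 | 2-{3-[2,6-dimethoxy-4-(2,4,6-trimethoxyphenoxy)phenoxy]-5-methoxyphenoxy}acetyl chloride | O=C(Cl)COc1cc(OC)cc(Oc2c(OC)cc(Oc3c(OC)cc(OC)cc3OC)cc2OC)c1 | intermediate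
12 | ethoxyacetylene | CCOC#C | starting material
13 | aryloxyketene, 2-(aryloxy)ethenone ArO–CH=C=O | O=C=COc1cc(OC)cc(Oc2c(OC)cc(Oc3c(OC)cc(OC)cc3OC)cc2OC)c1 | intermediate
14 | 4-(aryloxy)-3-ethoxycyclobut-2-en-1-one (racemic) | CCOC1=CC(=O)C1Oc2cc(OC)cc(Oc3c(OC)cc(Oc4c(OC)cc(OC)cc4OC)cc3OC)c2 | intermediate
15 | (3Z)-4-(aryloxy)-3-ethoxybuta-1,3-dien-1-one (aryloxy trans to the ketene carbon) | O=C=C/C(OCC)=C/Oc1cc(OC)cc(Oc2c(OC)cc(Oc3c(OC)cc(OC)cc3OC)cc2OC)c1 | intermediate
16 | 4-[(Z)-2-(aryloxy)-1-ethoxyethenyl]-3-ethoxycyclobut-2-en-1-one (racemic) | CCOC1=CC(=O)C1/C(OCC)=C/Oc2cc(OC)cc(Oc3c(OC)cc(Oc4c(OC)cc(OC)cc4OC)cc3OC)c2 | intermediate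
17 | (3E,5Z)-6-(aryloxy)-3,5-diethoxyhexa-1,3,5-trien-1-one | O=C=C/C(OCC)=C\C(OCC)=C\Oc1cc(OC)cc(Oc2c(OC)cc(Oc3c(OC)cc(OC)cc3OC)cc2OC)c1 | intermediate
18 | 6-(aryloxy)-3,5-diethoxycyclohexa-2,4-dien-1-one (racemic) | CCOC1=CC(=O)C(Oc2cc(OC)cc(Oc3c(OC)cc(Oc4c(OC)cc(OC)cc4OC)cc3OC)c2)C(OCC)=C1 | intermediate
19 | 2-{3-[2,6-dimethoxy-4-(2,4,6-trimethoxyphenoxy)phenoxy]-5-methoxyphenoxy}-3,5-diethoxyphenol | CCOc1cc(O)c(Oc2cc(OC)cc(Oc3c(OC)cc(Oc4c(OC)cc(OC)cc4OC)cc3OC)c2)c(OCC)c1 | intermediate
20 | CNP0159471.0, 2-{3-[2,6-dihydroxy-4-(2,4,6-trihydroxyphenoxy)phenoxy]-5-hydroxyphenoxy}benzene-1,3,5-triol (achiral) | Oc1cc(Oc2c(O)cc(O)cc2O)cc(Oc2c(O)cc(Oc3c(O)cc(O)cc3O)cc2O)c1 | target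

Total step count: 9. Longest linear sequence: 8 (steps 1, 2, 3, 5, 6, 7, 8, 9, counted from 1). Step 4 is the side branch.

Steps most likely to fail

Step 8. Several processes could defeat the cascade:
- The ketene may oligomerise faster than the alkyne captures it.
- The alkyne may decay by retro-ene fragmentation before the second addition.
- The cascade may stall at a cyclobutenone stage, because vinylogous ester stabilisation slows ring opening.
- The new phenol may be consumed by acylation.

The fallback uses known chemistry only, sets out from 5 (with 3 as second partner) and rejoins the route at 20; ring A is brought in ready-made. Phenol 5 would be coupled (CuI, picolinic acid, K3PO4, DMSO, 90 °C) with an excess of commercial 3,5-dibromoanisole to give the monobromide 2-(3-bromo-5-methoxyphenoxy)-1,3-dimethoxy-5-(2,4,6-trimethoxyphenoxy)benzene F1. A further Ullmann coupling of this bromide with 3 would give the nonamethyl ether 1-[2,6-dimethoxy-4-(2,4,6-trimethoxyphenoxy)phenoxy]-3-methoxy-5-(2,4,6-trimethoxyphenoxy)benzene F2. BBr3 cleavage as in step 9 would then lead to 20.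

Step 9. Cleavage may stop short at the slower ethyl ethers, and the free polyphenol may be lost to air oxidation and irreversible adsorption during isolation.

The fallback sets out from 19 and rejoins at 20. The crude BBr3 product would not be purified but acetylated at once (Ac2O, pyridine, DMAP, rt) to the nonaacetate 3-[2,6-diacetoxy-4-(2,4,6-triacetoxyphenoxy)phenoxy]-5-(2,4,6-triacetoxyphenoxy)phenyl acetate F3. This compound is stable to air and can be freed of partly dealkylated material on silica gel. Acid methanolysis (HCl generated from AcCl in MeOH, Ar, rt) and evaporation would then release 20 without chromatography of the free phenol.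

Step 5. C–O bond formation by the di-ortho-substituted phenoxide may be slow enough for ester hydrolysis, enolate side reactions or oxidation of the phenol to take over.

The fallback sets out from 6 and 5 and rejoins at 9; the ester is installed only after the coupling. Phenol 6 would be benzylated (BnBr, K2CO3, DMF) to 1-(benzyloxy)-3-bromo-5-methoxybenzene F4. Coupling with 5 under the CuI/picolinic acid conditions would give 2-[3-(benzyloxy)-5-methoxyphenoxy]-1,3-dimethoxy-5-(2,4,6-trimethoxyphenoxy)benzene F5. Hydrogenolysis (H2, Pd/C) would give 3-[2,6-dimethoxy-4-(2,4,6-trimethoxyphenoxy)phenoxy]-5-methoxyphenol F6, and alkylation with 7 (K2CO3, acetone) would give 9.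

Further compounds
F1 | step 8 | 2-(3-bromo-5-methoxyphenoxy)-1,3-dimethoxy-5-(2,4,6-trimethoxyphenoxy)benzene | COc1cc(Br)cc(Oc2c(OC)cc(Oc3c(OC)cc(OC)cc3OC)cc2OC)c1
F2 | step 8 | 1-[2,6-dimethoxy-4-(2,4,6-trimethoxyphenoxy)phenoxy]-3-methoxy-5-(2,4,6-trimethoxyphenoxy)benzene | COc1cc(Oc2c(OC)cc(OC)cc2OC)cc(Oc2c(OC)cc(Oc3c(OC)cc(OC)cc3OC)cc2OC)c1
F3 | step 9 | 3-[2,6-diacetoxy-4-(2,4,6-triacetoxyphenoxy)phenoxy]-5-(2,4,6-triacetoxyphenoxy)phenyl acetate | CC(=O)Oc1cc(Oc2c(OC(C)=O)cc(OC(C)=O)cc2OC(C)=O)cc(Oc2c(OC(C)=O)cc(Oc3c(OC(C)=O)cc(OC(C)=O)cc3OC(C)=O)cc2OC(C)=O)c1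
F4 | step 5 | 1-(benzyloxy)-3-bromo-5-methoxybenzene | COc1cc(Br)cc(OCc2ccccc2)c1
F5 | step 5 | 2-[3-(benzyloxy)-5-methoxyphenoxy]-1,3-dimethoxy-5-(2,4,6-trimethoxyphenoxy)benzene | COc1cc(OCc2ccccc2)cc(Oc2c(OC)cc(Oc3c(OC)cc(OC)cc3OC)cc2OC)c1
F6 | step 5 | 3-[2,6-dimethoxy-4-(2,4,6-trimethoxyphenoxy)phenoxy]-5-methoxyphenol | COc1cc(O)cc(Oc2c(OC)cc(Oc3c(OC)cc(OC)cc3OC)cc2OC)c1
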